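**Retrosynthetic overview**

1. The target comes from MOM removal of a (3R)-3-hydroxy-5,7-bis(MOM)isoflavanone, whose C3–OH (the only stereocentre) is set by reagent-controlled hydroxylation of the racemic isoflavanone enolate.
2. The isoflavanone comes from 1,4-reduction of the isoflavone, which is made by one-carbon annulation of a 2-hydroxydeoxybenzoin.
3. The deoxybenzoin comes from oxidation and Pd-mediated deallylation/decarboxylation of a β-hydroxy ester. That ester is made by the key intermolecular aldol addition (C3–C4 bond) of a B-ring allyl arylacetate enolate to an A-ring aldehyde.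
4. The B-ring ester comes from an arylmalonate, made from the aryl bromide, made by I/Mg exchange and prenylation of 1-bromo-3-iodo-2,4-dimethoxybenzene, made from 1,3-dimethoxybenzene. The A-ring aldehyde comes from 2,4,6-trihydroxybenzaldehyde (two MOM, one allyl).
5. Ring order: both benzene rings are bought; the pyranone ring is the only ring made (O1–C2 and C2–C3, at the isoflavone stage).

Assumption: the given SMILES corresponds to the (3R) configuration (chroman-4-one numbering is used throughout).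

**Route**

Step 1
Reactants: 1 1,3-dimethoxybenzene
Product: 3 2-iodo-1,3-dimethoxybenzene, via 2,6-dimethoxyphenyllithium 2 (not isolated)
Conditions: n-BuLi, THF, 0 °C → rt; I2, −78 °C → rt
Reagents that add atoms: n-butyllithium, [Li]CCCC (Li of 2); iodine, II
Why: Directed ortho-metalation removes the C2–H flanked by both methoxy groups, and the aryllithium is trapped by iodine.

Step 2
Reactants: 3 2-iodo-1,3-dimethoxybenzene
Product: 4 1-bromo-3-iodo-2,4-dimethoxybenzene
Conditions: NBS (1.0 equiv), MeCN, 0 °C → rt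
Reagents that add atoms: N-bromosuccinimide, O=C1CCC(=O)N1Br
Why: Electrophilic aromatic bromination goes to C4, which is para to one methoxy and ortho to the other; C4 and C6 are equivalent, so one monobromide forms.

Step 3
Reactants: 4 1-bromo-3-iodo-2,4-dimethoxybenzene; 5 prenyl bromide (1-bromo-3-methylbut-2-ene)
Product: 7 1-bromo-2,4-dimethoxy-3-(3-methylbut-2-en-1-yl)benzene, via aryl Grignard 6 (not isolated)
Conditions: i-PrMgCl·LiCl, THF, −20 → 0 °C; CuBr·SMe2 (10 mol %), 5, 0 °C → rt
Reagents that add atoms: isopropylmagnesium chloride, CC(C)[Mg]Cl (Mg and Cl of 6)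
Why: Halogen–magnesium exchange is much faster at iodine than at bromine, and copper-catalysed allylic substitution at the primary carbon of prenyl bromide gives the linear prenyl arene with the bromide intact.

Step 4
Reactants: 7 1-bromo-2,4-dimethoxy-3-(3-methylbut-2-en-1-yl)benzene; 8 diethyl malonate
Product: 9 diethyl 2-[2,4-dimethoxy-3-(3-methylbut-2-en-1-yl)phenyl]malonate
Conditions: Pd(OAc)2 (2 mol %), t-Bu3P·HBF4 (4 mol %), K3PO4, toluene, 90 °C
Reagents that add atoms: none
Why: Pd-catalysed α-arylation of a malonate (Buchwald–Hartwig-type enolate coupling) with a bulky electron-rich phosphine accepts electron-rich ortho-substituted bromides and leaves the isolated trisubstituted alkene alone.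

Step 5
Reactants: 9 diethyl 2-[2,4-dimethoxy-3-(3-methylbut-2-en-1-yl)phenyl]malonate
Product: 11 2-[2,4-dimethoxy-3-(3-methylbut-2-en-1-yl)phenyl]acetic acid, via arylmalonic acid 10 (not isolated)
Conditions: NaOH, EtOH/H2O, 70 °C; 1 M HCl, 0 °C (pH 2), extract; toluene, 100 °C
Reagents that add atoms: sodium hydroxide, [Na+].[OH-]
Why: Saponification followed by thermal decarboxylation of the arylmalonic acid exposes the prenyl group only to brief cold dilute acid.

Step 6
Reactants: 11 2-[2,4-dimethoxy-3-(3-methylbut-2-en-1-yl)phenyl]acetic acid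
Product: 12 allyl 2-[2,4-dimethoxy-3-(3-methylbut-2-en-1-yl)phenyl]acetate
Conditions: allyl bromide, K2CO3, DMF, rt
Reagents that add atoms: allyl bromide, C=CCBr
Why: SN2 O-alkylation of the carboxylate gives an ester that is later removed under neutral Pd(0) conditions.

Step 7
Reactants: 13 2,4,6-trihydroxybenzaldehyde
Product: 14 2-hydroxy-4,6-bis(methoxymethoxy)benzaldehyde
Conditions: MOMCl (2.2 equiv), i-Pr2NEt, CH2Cl2, 0 °C → rt
Reagents that add atoms: chloromethyl methyl ether, COCCl
Why: In this Williamson-type protection the phenol hydrogen-bonded to the aldehyde is the least nucleophilic, so two equivalents cap the other two hydroxyls.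

Step 8
Reactants: 14 2-hydroxy-4,6-bis(methoxymethoxy)benzaldehyde
Product: 15 2-(allyloxy)-4,6-bis(methoxymethoxy)benzaldehyde
Conditions: allyl bromide, K2CO3, DMF, 50 °C
Reagents that add atoms: allyl bromide, C=CCBr
Why: Williamson ether synthesis masks the remaining chelated phenol with a group orthogonal to MOM that is removed together with the allyl ester.

Step 9 (key step)
Reactants: 12 allyl 2-[2,4-dimethoxy-3-(3-methylbut-2-en-1-yl)phenyl]acetate; 15 2-(allyloxy)-4,6-bis(methoxymethoxy)benzaldehyde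
Product: 17 allyl 3-[2-(allyloxy)-4,6-bis(methoxymethoxy)phenyl]-2-[2,4-dimethoxy-3-(3-methylbut-2-en-1-yl)phenyl]-3-hydroxypropanoate (racemic syn/anti mixture), via ester lithium enolate 16 (not isolated)
Conditions: LDA, THF, −78 °C; 15, −78 °C, 1 h; AcOH, −78 °C
Reagents that add atoms: lithium diisopropylamide, [Li+].CC(C)[N-]C(C)C (Li of 16)
Why: Intermolecular aldol addition of the lithium ester enolate to the non-enolisable aldehyde makes the C3–C4 bond that joins the B- and A-ring fragments under basic conditions the prenyl group tolerates (it would not survive a Friedel–Crafts or Hoesch acylation); both new stereocentres are erased later, so their ratio does not matter.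

Step 10
Reactants: 17 the aldol adduct
Product: 18 allyl 3-[2-(allyloxy)-4,6-bis(methoxymethoxy)phenyl]-2-[2,4-dimethoxy-3-(3-methylbut-2-en-1-yl)phenyl]-3-oxopropanoate (racemic)
Conditions: Dess–Martin periodinane, NaHCO3, CH2Cl2, 0 °C → rt
Reagents that add atoms: none
Why: Buffered Dess–Martin oxidation converts the secondary benzylic alcohol into the β-keto ester without affecting MOM ethers or any of the three alkenes.

Step 11
Reactants: 18 the β-keto allyl ester
Product: 20 2-[2,4-dimethoxy-3-(3-methylbut-2-en-1-yl)phenyl]-1-[2-hydroxy-4,6-bis(methoxymethoxy)phenyl]ethan-1-one, via keto acid 19 (not isolated)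
Conditions: Pd(PPh3)4 (5 mol %), morpholine (6 equiv), THF, rt → 40 °C
Reagents that add atoms: none
Why: In this Tsuji–Trost deallylation Pd(0) ionises the allyl ester (fast) and the allyl aryl ether, excess morpholine traps both π-allyl fragments before C-allylation can occur, and the β-keto acid loses CO2 to give the 2-hydroxydeoxybenzoin.

Step 12
Reactants: 20 the 2-hydroxydeoxybenzoin
Product: 22 3-[2,4-dimethoxy-3-(3-methylbut-2-en-1-yl)phenyl]-5,7-bis(methoxymethoxy)-4H-chromen-4-one, via enaminone 21 (not isolated)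
Conditions: DMF-DMA (3 equiv), toluene, 90 °C
Reagents that add atoms: N,N-dimethylformamide dimethyl acetal, COC(OC)N(C)C
Why: Enaminone formation at the activated methylene followed by addition–elimination of the ortho phenol is the standard isoflavone annulation and closes the pyranone ring (supplying C2).

Step 13
Reactants: 22 the isoflavone
Product: 24 rac-3-[2,4-dimethoxy-3-(3-methylbut-2-en-1-yl)phenyl]-5,7-bis(methoxymethoxy)chroman-4-one, via lithium enolate 23 (not isolated)
Conditions: L-Selectride (1.2 equiv), THF, −78 °C; AcOH, −78 °C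
Reagents that add atoms: lithium tri-sec-butylborohydride, [Li+].CCC(C)[BH-](C(C)CC)C(C)CC (Li of 23)
Why: Conjugate (1,4-) hydride addition of the bulky borohydride at the unsubstituted C2 of the chromone gives the enolate, which is protonated to the racemic isoflavanone; the prenyl alkene is inert.

Step 14
Reactants: 24 the racemic isoflavanone
Product: 26 (3R)-3-[2,4-dimethoxy-3-(3-methylbut-2-en-1-yl)phenyl]-3-hydroxy-5,7-bis(methoxymethoxy)chroman-4-one, via sodium enolate 25 (not isolated)
Conditions: NaHMDS (1.2 equiv), THF, −78 °C; (+)-[(8,8-dimethoxycamphoryl)sulfonyl]oxaziridine (1.5 equiv), −78 → −40 °C; AcOH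
Reagents that add atoms: sodium hexamethyldisilazide, [Na+].C[Si](C)(C)[N-][Si](C)(C)C (Na of 25); (+)-[(8,8-dimethoxycamphoryl)sulfonyl]oxaziridine, CC1(C)[C@@H]2CC[C@]13CS(=O)(=O)N4O[C@@]34C2(OC)OC
Why: In this Davis asymmetric enolate hydroxylation the planar enolate attacks the oxaziridine oxygen on the face left open by the camphor ketal, and by analogy with 3-benzyl-5,7-dialkoxychroman-4-one and 2-alkyl-1-tetralone enolates the (+)-reagent should give the (R)-α-ketol; this sense is recalled from precedent and must be confirmed, with ee checked by chiral HPLC.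

Step 15
Reactants: 26 the (3R)-bis-MOM ether
Product: 27 (3R)-3-[2,4-dimethoxy-3-(3-methylbut-2-en-1-yl)phenyl]-3,5,7-trihydroxychroman-4-one
Conditions: HCl (cat., 2 M in MeOH), MeOH/THF, 40 °C
Reagents that add atoms: none
Why: Acid-catalysed acetal exchange removes both MOM groups; the prenyl group has no ortho hydroxyl to cyclise onto, C3 carries no hydrogen (so it cannot epimerise), and the tertiary α-ketol should not ionise in dilute acid at 40 °C.

**Compound list**

1 | 1,3-dimethoxybenzene | COc1cccc(OC)c1 | starting material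
2 | 2,6-dimethoxyphenyllithium | COc1cccc(OC)c1[Li] | intermediate
3 | 2-iodo-1,3-dimethoxybenzene | COc1cccc(OC)c1I | intermediate
4 | 1-bromo-3-iodo-2,4-dimethoxybenzene | COc1ccc(Br)c(OC)c1I | intermediate
5 | prenyl bromide (1-bromo-3-methylbut-2-ene) | CC(C)=CCBr | starting material
6 | (3-bromo-2,6-dimethoxyphenyl)magnesium chloride | COc1ccc(Br)c(OC)c1[Mg]Cl | intermediate
7 | 1-bromo-2,4-dimethoxy-3-(3-methylbut-2-en-1-yl)benzene | COc1ccc(Br)c(OC)c1CC=C(C)C | intermediate
8 | diethyl malonate | CCOC(=O)CC(=O)OCC | starting material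
9 | diethyl 2-[2,4-dimethoxy-3-(3-methylbut-2-en-1-yl)phenyl]malonate | CCOC(=O)C(C(=O)OCC)c1ccc(OC)c(CC=C(C)C)c1OC | intermediate
10 | 2-[2,4-dimethoxy-3-(3-methylbut-2-en-1-yl)phenyl]malonic acid | OC(=O)C(C(=O)O)c1ccc(OC)c(CC=C(C)C)c1OC | intermediate
11 | 2-[2,4-dimethoxy-3-(3-methylbut-2-en-1-yl)phenyl]acetic acid | OC(=O)Cc1ccc(OC)c(CC=C(C)C)c1OC | intermediate
12 | allyl 2-[2,4-dimethoxy-3-(3-methylbut-2-en-1-yl)phenyl]acetate | C=CCOC(=O)Cc1ccc(OC)c(CC=C(C)C)c1OC | intermediate
13 | 2,4,6-trihydroxybenzaldehyde | O=Cc1c(O)cc(O)cc1O | starting material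
14 | 2-hydroxy-4,6-bis(methoxymethoxy)benzaldehyde | COCOc1cc(O)c(C=O)c(OCOC)c1 | intermediate
15 | 2-(allyloxy)-4,6-bis(methoxymethoxy)benzaldehyde | C=CCOc1cc(OCOC)cc(OCOC)c1C=O | intermediate
16 | lithium enolate of allyl ester 12 | C=CCOC(O[Li])=Cc1ccc(OC)c(CC=C(C)C)c1OC | intermediate
17 | allyl 3-[2-(allyloxy)-4,6-bis(methoxymethoxy)phenyl]-2-[2,4-dimethoxy-3-(3-methylbut-2-en-1-yl)phenyl]-3-hydroxypropanoate (racemic syn/anti mixture) | C=CCOC(=O)C(c1ccc(OC)c(CC=C(C)C)c1OC)C(O)c1c(OCC=C)cc(OCOC)cc1OCOC | intermediate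
18 | allyl 3-[2-(allyloxy)-4,6-bis(methoxymethoxy)phenyl]-2-[2,4-dimethoxy-3-(3-methylbut-2-en-1-yl)phenyl]-3-oxopropanoate (racemic) | C=CCOC(=O)C(c1ccc(OC)c(CC=C(C)C)c1OC)C(=O)c1c(OCC=C)cc(OCOC)cc1OCOC | intermediate
19 | 2-[2,4-dimethoxy-3-(3-methylbut-2-en-1-yl)phenyl]-3-[2-hydroxy-4,6-bis(methoxymethoxy)phenyl]-3-oxopropanoic acid | OC(=O)C(c1ccc(OC)c(CC=C(C)C)c1OC)C(=O)c1c(O)cc(OCOC)cc1OCOC | intermediate
20 | 2-[2,4-dimethoxy-3-(3-methylbut-2-en-1-yl)phenyl]-1-[2-hydroxy-4,6-bis(methoxymethoxy)phenyl]ethan-1-one | COCOc1cc(O)c(C(=O)Cc2ccc(OC)c(CC=C(C)C)c2OC)c(OCOC)c1 | intermediate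
21 | 3-(dimethylamino)-2-[2,4-dimethoxy-3-(3-methylbut-2-en-1-yl)phenyl]-1-[2-hydroxy-4,6-bis(methoxymethoxy)phenyl]prop-2-en-1-one | CN(C)C=C(c1ccc(OC)c(CC=C(C)C)c1OC)C(=O)c1c(O)cc(OCOC)cc1OCOC | intermediate
22 | 3-[2,4-dimethoxy-3-(3-methylbut-2-en-1-yl)phenyl]-5,7-bis(methoxymethoxy)-4H-chromen-4-one | COCOc1cc(OCOC)c2c(c1)occ(-c1ccc(OC)c(CC=C(C)C)c1OC)c2=O | intermediate
23 | lithium 3-[2,4-dimethoxy-3-(3-methylbut-2-en-1-yl)phenyl]-5,7-bis(methoxymethoxy)-2H-chromen-4-olate | COCOc1cc(OCOC)c2c(c1)OCC(c1ccc(OC)c(CC=C(C)C)c1OC)=C2O[Li] | intermediate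
24 | rac-3-[2,4-dimethoxy-3-(3-methylbut-2-en-1-yl)phenyl]-5,7-bis(methoxymethoxy)chroman-4-one | COCOc1cc(OCOC)c2c(c1)OCC(c1ccc(OC)c(CC=C(C)C)c1OC)C2=O | intermediate
25 | sodium 3-[2,4-dimethoxy-3-(3-methylbut-2-en-1-yl)phenyl]-5,7-bis(methoxymethoxy)-2H-chromen-4-olate | COCOc1cc(OCOC)c2c(c1)OCC(c1ccc(OC)c(CC=C(C)C)c1OC)=C2O[Na] | intermediate
26 | (3R)-3-[2,4-dimethoxy-3-(3-methylbut-2-en-1-yl)phenyl]-3-hydroxy-5,7-bis(methoxymethoxy)chroman-4-one | COc1ccc([C@@]2(O)COc3cc(OCOC)cc(OCOC)c3C2=O)c(OC)c1CC=C(C)C | intermediate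
27 | (3R)-3-[2,4-dimethoxy-3-(3-methylbut-2-en-1-yl)phenyl]-3,5,7-trihydroxychroman-4-one | COc1ccc([C@@]2(O)COc3cc(O)cc(O)c3C2=O)c(OC)c1CC=C(C)C | target

**Step count and risks**

Total steps: 15. Longest linear sequence: 13 (steps 1–6 and 9–15).

Risk 1, step 9 (aldol). The di-ortho-substituted, electron-rich aldehyde and the stabilised arylacetate enolate may give low conversion or a retro-aldol on work-up. The fallback makes the same C3–C4 bond by an irreversible crossed Claisen condensation. It sets out from 15, which is oxidised (NaClO2, NaH2PO4, 2-methyl-2-butene, t-BuOH/H2O) to 2-(allyloxy)-4,6-bis(methoxymethoxy)benzoic acid F1. This is activated with 1,1'-carbonyldiimidazole in THF to 1-[2-(allyloxy)-4,6-bis(methoxymethoxy)benzoyl]-1H-imidazole F2. Addition of F2 to 2.2 equiv of enolate 16 (from 12 and LDA, THF, −78 → 0 °C) gives the β-keto ester after AcOH quench, the second equivalent of enolate deprotonating the product and driving the acylation. The fallback comes back to the route at 18, so step 10 is skipped.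

Risk 2, step 14 (asymmetric hydroxylation). The ee may be insufficient for this α-aryl enolate, the sense of induction may be the reverse of the analogy, or the enolate may ring-open by β-elimination. If only the sense is wrong, the (−)-reagent is used. If the selectivity itself is poor, the stereocentre is obtained by separation instead of induction. The fallback sets out from 24, which is hydroxylated without stereocontrol (NaHMDS, THF, −78 °C, then racemic trans-2-(phenylsulfonyl)-3-phenyloxaziridine) to racemic 3-[2,4-dimethoxy-3-(3-methylbut-2-en-1-yl)phenyl]-3-hydroxy-5,7-bis(methoxymethoxy)chroman-4-one F3. This is resolved by preparative chiral-phase SFC (amylose tris(3,5-dimethylphenylcarbamate)); the (3R)-enantiomer is 26, where the fallback comes back to the route.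

Risk 3, step 15 (acidic MOM removal). The tertiary benzylic α-ketol could dehydrate to the isoflavone, or the prenyl group could add HCl or methanol. The fallback moves the acid step to before the tertiary alcohol exists and finishes with fluoride. It sets out from 24, which is treated with HCl in MeOH at 45 °C to give rac-3-[2,4-dimethoxy-3-(3-methylbut-2-en-1-yl)phenyl]-5,7-dihydroxychroman-4-one F4. Silylation (TBSCl, imidazole, DMF, rt) gives rac-5,7-bis(tert-butyldimethylsilyloxy)-3-[2,4-dimethoxy-3-(3-methylbut-2-en-1-yl)phenyl]chroman-4-one F5. Hydroxylation exactly as in step 14 gives (3R)-5,7-bis(tert-butyldimethylsilyloxy)-3-[2,4-dimethoxy-3-(3-methylbut-2-en-1-yl)phenyl]-3-hydroxychroman-4-one F6. Desilylation with TBAF/AcOH (1:1) in THF at 0 °C comes back to the route at 27.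

**Further compounds**

F1 | step 9 | 2-(allyloxy)-4,6-bis(methoxymethoxy)benzoic acid | C=CCOc1cc(OCOC)cc(OCOC)c1C(=O)O
F2 | step 9 | 1-[2-(allyloxy)-4,6-bis(methoxymethoxy)benzoyl]-1H-imidazole | C=CCOc1cc(OCOC)cc(OCOC)c1C(=O)n1ccnc1
F3 | step 14 | racemic 3-[2,4-dimethoxy-3-(3-methylbut-2-en-1-yl)phenyl]-3-hydroxy-5,7-bis(methoxymethoxy)chroman-4-one | COc1ccc(C2(O)COc3cc(OCOC)cc(OCOC)c3C2=O)c(OC)c1CC=C(C)C
F4 | step 15 | rac-3-[2,4-dimethoxy-3-(3-methylbut-2-en-1-yl)phenyl]-5,7-dihydroxychroman-4-one | COc1ccc(C2COc3cc(O)cc(O)c3C2=O)c(OC)c1CC=C(C)C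
F5 | step 15 | rac-5,7-bis(tert-butyldimethylsilyloxy)-3-[2,4-dimethoxy-3-(3-methylbut-2-en-1-yl)phenyl]chroman-4-one | COc1ccc(C2COc3cc(O[Si](C)(C)C(C)(C)C)cc(O[Si](C)(C)C(C)(C)C)c3C2=O)c(OC)c1CC=C(C)C
F6 | step 15 | (3R)-5,7-bis(tert-butyldimethylsilyloxy)-3-[2,4-dimethoxy-3-(3-methylbut-2-en-1-yl)phenyl]-3-hydroxychroman-4-one | COc1ccc([C@@]2(O)COc3cc(O[Si](C)(C)C(C)(C)C)cc(O[Si](C)(C)C(C)(C)C)c3C2=O)c(OC)c1CC=C(C)C
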